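**Retrosynthetic overview**
1. Target 20 ⇐ bis-silyl ether 19 (desilylation) ⇐ benzyl ether 18 (benzyl ether → benzoate) ⇐ epoxy ketone 13 (α-hydroxylation, reduction, acetylation).
2. Key disconnection: 13 ⇐ cyclopentyl ketol 9 by an acyloin ring expansion (five- to six-membered ring) in which the oxirane carbon migrates, relayed into a Payne shift that builds the C1–C6 epoxide.
3. 9 ⇐ epoxy ketone 3 + ethynylmagnesium bromide 4 + benzyl alcohol 7 (alkyne → benzyloxymethyl ketone).
4. 3 ⇐ (S)-4-hydroxycyclopent-2-en-1-one 1 (silylation, trans epoxidation).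
5. Ring order: cyclopentane (bought) → oxirane on it → cyclohexanone by ring expansion → oxirane moved onto the quaternary carbon in the same operation.

Assumption: (S)-4-hydroxycyclopent-2-en-1-one (1) is taken as a commercial, enantiopure starting material.

**Step 1**
Reactants: 1 (S)-4-hydroxycyclopent-2-en-1-one
Product: 2 (S)-4-[(tert-butyldimethylsilyl)oxy]cyclopent-2-en-1-one
Conditions: TBSCl, imidazole, CH2Cl2, 0 °C → rt
Reagents that add atoms: tert-butyldimethylsilyl chloride, CC(C)(C)[Si](C)(C)Cl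
Why: Standard imidazole-promoted silyl ether formation; the stereocentre is untouched.

**Step 2**
Reactants: 2 (S)-4-[(tert-butyldimethylsilyl)oxy]cyclopent-2-en-1-one
Product: 3 (1R,4S,5S)-4-[(tert-butyldimethylsilyl)oxy]-6-oxabicyclo[3.1.0]hexan-2-one
Conditions: 30% H2O2, NaOH (0.2 equiv), MeOH, −20 → 0 °C
Reagents that add atoms: hydrogen peroxide, OO
Why: Weitz–Scheffer nucleophilic epoxidation, in which hydroperoxide attacks the enone face opposite the bulky 4-silyloxy group to give the trans epoxy ketone; this fixes the future C5 oxygen of the target and, after the inversion in step 5, C6.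

**Step 3**
Reactants: 3 (1R,4S,5S)-4-[(tert-butyldimethylsilyl)oxy]-6-oxabicyclo[3.1.0]hexan-2-one; 4 ethynylmagnesium bromide
Product: 6 tert-butyl{[(1R,2R,4S,5S)-2-ethynyl-2-[(trimethylsilyl)oxy]-6-oxabicyclo[3.1.0]hexan-4-yl]oxy}dimethylsilane, via bromomagnesium alkoxide 5 (not isolated)
Conditions: THF, −78 °C; then TMSCl, imidazole (cat.), −78 °C → rt
Reagents that add atoms: chlorotrimethylsilane, C[Si](C)(C)Cl
Why: Grignard 1,2-addition of the acetylide from the face opposite the adjacent oxirane C–O bond (Felkin-type control by the α-oxygen) places the tertiary oxygen cis to the oxirane oxygen, and the alkoxide is silylated in the flask so that no free propargylic hydroxyl can intercept the gold carbene in step 4.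

**Step 4**
Reactants: 6 tert-butyl{[(1R,2R,4S,5S)-2-ethynyl-2-[(trimethylsilyl)oxy]-6-oxabicyclo[3.1.0]hexan-4-yl]oxy}dimethylsilane; 7 benzyl alcohol
Product: 9 2-(benzyloxy)-1-[(1R,2S,4S,5S)-4-[(tert-butyldimethylsilyl)oxy]-2-hydroxy-6-oxabicyclo[3.1.0]hexan-2-yl]ethan-1-one, via TMS-protected benzyloxymethyl ketone 8 (not isolated)
Conditions: (Mor-DalPhos)AuCl (5 mol%), AgNTf2 (5 mol%), 8-methylquinoline N-oxide (1.5 equiv), 7 (3 equiv), PhCl, rt; then citric acid, MeOH, 0 °C [Mor-DalPhos = di(1-adamantyl)(2-morpholinophenyl)phosphine]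
Reagents that add atoms: 8-methylquinoline N-oxide, Cc1cccc2ccc[n+]([O-])c12
Why: Oxidative gold catalysis, in which the N-oxide adds to the gold-bound terminal alkyne at the internal carbon, N–O cleavage gives an α-oxo gold carbene and O–H insertion of benzyl alcohol gives the benzyloxymethyl ketone; the acid methanolysis then removes only the TMS ether, and no stereocentre is touched.

**Step 5**
Reactants: 9 2-(benzyloxy)-1-[(1R,2S,4S,5S)-4-[(tert-butyldimethylsilyl)oxy]-2-hydroxy-6-oxabicyclo[3.1.0]hexan-2-yl]ethan-1-one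
Product: 13 (1S,4S,5S,6S)-1-[(benzyloxy)methyl]-4,5-bis[(tert-butyldimethylsilyl)oxy]-7-oxabicyclo[4.1.0]heptan-2-one, via potassium alkoxide of the ketol 10 (not isolated), via ring-expanded potassium alkoxide 11 (not isolated), via Payne-shifted potassium alkoxide 12 (not isolated)
Conditions: KN(SiMe3)2 (1.05 equiv), 18-crown-6, THF, −78 → 0 °C; then TBSOTf (1.1 equiv), −78 °C
Reagents that add atoms: tert-butyldimethylsilyl trifluoromethanesulfonate, CC(C)(C)[Si](C)(C)OS(=O)(=O)C(F)(F)F
Why: Proposed new method: the naked potassium alkoxide 10 should undergo an anionic α-ketol (acyloin) ring expansion in which the oxirane carbon C1, not the C3 methylene, migrates to the side-chain carbonyl (the migrating carbon carries carbanion character in the base-mediated shift, which the s-rich, oxygen-bearing oxiranyl carbon supports better, and the alternative ketol cannot react further and can revert), through the dipole-minimised anti O–C–C=O rotamer so that the new tertiary alkoxide of 11 lies on the face opposite the oxirane oxygen (this sets the quaternary centre, C1 of 13); that alkoxide then opens the neighbouring oxirane from the back (Payne shift, inversion at C6, retention at C5) and the released secondary alkoxide 12 is removed irreversibly by TBSOTf; the closest known reactions are the base-induced ring expansion of 1-acylcyclopentanols to 2-hydroxycyclohexanones (steroid D-homoannulation) and the Payne rearrangement, but an oxiranyl migrating group and the coupling of the two events are without precedent.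

**Step 6**
Reactants: 13 (1S,4S,5S,6S)-1-[(benzyloxy)methyl]-4,5-bis[(tert-butyldimethylsilyl)oxy]-7-oxabicyclo[4.1.0]heptan-2-one
Product: 15 (1S,3S,4S,5S,6S)-1-[(benzyloxy)methyl]-4,5-bis[(tert-butyldimethylsilyl)oxy]-3-hydroxy-7-oxabicyclo[4.1.0]heptan-2-one, via sodium enolate 14 (not isolated)
Conditions: NaN(SiMe3)2, THF, −78 °C; then 2-(phenylsulfonyl)-3-phenyloxaziridine, −78 °C; AcOH quench
Reagents that add atoms: 2-(phenylsulfonyl)-3-phenyloxaziridine, O=S(=O)(c1ccccc1)N1OC1c1ccccc1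
Why: Davis enolate hydroxylation, in which the ketone can enolise only toward C3 and the oxaziridine approaches the enolate face opposite the neighbouring 4-silyloxy group, giving the 3-hydroxyl trans to it (also the all-equatorial, thermodynamic epimer).

**Step 7**
Reactants: 15 (1S,3S,4S,5S,6S)-1-[(benzyloxy)methyl]-4,5-bis[(tert-butyldimethylsilyl)oxy]-3-hydroxy-7-oxabicyclo[4.1.0]heptan-2-one; 16 acetic anhydride
Product: 18 (1S,2R,3R,4S,5S,6S)-1-[(benzyloxy)methyl]-4,5-bis[(tert-butyldimethylsilyl)oxy]-7-oxabicyclo[4.1.0]heptane-2,3-diyl diacetate, via diol 17 (not isolated)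
Conditions: Me4NBH(OAc)3, MeCN/AcOH (1:1), −30 °C; then 16, pyridine, DMAP, 0 °C → rt, same flask
Reagents that add atoms: none
Why: Hydroxyl-assisted triacetoxyborohydride reduction (Saksena–Evans type), in which hydride is delivered from the boron bound to the 3-hydroxyl to the axial face of the ketone anti to the oxirane C–O bond, giving the equatorial 2-hydroxyl trans to the 3-hydroxyl and cis to the epoxide oxygen; DMAP-catalysed acetylation then caps both hydroxyls.

**Step 8**
Reactants: 18 (1S,2R,3R,4S,5S,6S)-1-[(benzyloxy)methyl]-4,5-bis[(tert-butyldimethylsilyl)oxy]-7-oxabicyclo[4.1.0]heptane-2,3-diyl diacetate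
Product: 19 [(1S,2R,3R,4S,5S,6S)-2,3-diacetoxy-4,5-bis[(tert-butyldimethylsilyl)oxy]-7-oxabicyclo[4.1.0]heptan-1-yl]methyl benzoate
Conditions: RuCl3 (5 mol%), NaIO4 (4 equiv), EtOAc/MeCN/H2O, rt
Reagents that add atoms: sodium periodate, [Na+].[O-]I(=O)(=O)=O
Why: RuO4 formed from RuCl3 and NaIO4 oxidises the benzylic CH2 of the benzyl ether to the benzoate (benzyl ether to benzoate oxidation), while silyl ethers, acetates and the electron-poor epoxide are inert; no stereocentre is touched.

**Step 9**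
Reactants: 19 [(1S,2R,3R,4S,5S,6S)-2,3-diacetoxy-4,5-bis[(tert-butyldimethylsilyl)oxy]-7-oxabicyclo[4.1.0]heptan-1-yl]methyl benzoate
Product: 20 [(1S,2R,3S,4R,5R,6S)-2,3-diacetoxy-4,5-dihydroxy-7-oxabicyclo[4.1.0]heptan-1-yl]methyl benzoate
Conditions: HF·pyridine, pyridine, THF, 0 °C → rt
Reagents that add atoms: none
Why: Fluoride desilylation under buffered acidic conditions removes both secondary TBS ethers without acetyl migration or opening of the deactivated trisubstituted epoxide; no stereocentre is touched.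

**Compound list**
1 | (S)-4-hydroxycyclopent-2-en-1-one | O=C1C=C[C@@H](O)C1 | starting material
2 | (S)-4-[(tert-butyldimethylsilyl)oxy]cyclopent-2-en-1-one | O=C1C=C[C@@H](O[Si](C)(C)C(C)(C)C)C1 | intermediate
3 | (1R,4S,5S)-4-[(tert-butyldimethylsilyl)oxy]-6-oxabicyclo[3.1.0]hexan-2-one (epoxide trans to the silyloxy group) | C1[C@H](O[Si](C)(C)C(C)(C)C)[C@H]2O[C@H]2C1=O | intermediate
4 | ethynylmagnesium bromide | C#C[Mg]Br | starting material
5 | bromomagnesium (1R,2R,4S,5S)-4-[(tert-butyldimethylsilyl)oxy]-2-ethynyl-6-oxabicyclo[3.1.0]hexan-2-olate (alkoxide oxygen cis to the oxirane oxygen) | C1[C@H](O[Si](C)(C)C(C)(C)C)[C@H]2O[C@H]2[C@@]1(C#C)O[Mg]Br | intermediate (not isolated)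
6 | tert-butyl{[(1R,2R,4S,5S)-2-ethynyl-2-[(trimethylsilyl)oxy]-6-oxabicyclo[3.1.0]hexan-4-yl]oxy}dimethylsilane | C1[C@H](O[Si](C)(C)C(C)(C)C)[C@H]2O[C@H]2[C@@]1(C#C)O[Si](C)(C)C | intermediate
7 | benzyl alcohol | OCc1ccccc1 | starting material
8 | 2-(benzyloxy)-1-[(1R,2S,4S,5S)-4-[(tert-butyldimethylsilyl)oxy]-2-[(trimethylsilyl)oxy]-6-oxabicyclo[3.1.0]hexan-2-yl]ethan-1-one | C1[C@H](O[Si](C)(C)C(C)(C)C)[C@H]2O[C@H]2[C@@]1(C(=O)COCc1ccccc1)O[Si](C)(C)C | intermediate (not isolated)
9 | 2-(benzyloxy)-1-[(1R,2S,4S,5S)-4-[(tert-butyldimethylsilyl)oxy]-2-hydroxy-6-oxabicyclo[3.1.0]hexan-2-yl]ethan-1-one | C1[C@H](O[Si](C)(C)C(C)(C)C)[C@H]2O[C@H]2[C@@]1(C(=O)COCc1ccccc1)O | intermediate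
10 | potassium alkoxide of ketol 9 | C1[C@H](O[Si](C)(C)C(C)(C)C)[C@H]2O[C@H]2[C@@]1(C(=O)COCc1ccccc1)[O-].[K+] | intermediate (not isolated)
11 | potassium 2-[(benzyloxy)methyl]-5-[(tert-butyldimethylsilyl)oxy]-3-oxo-7-oxabicyclo[4.1.0]heptan-2-olate (alkoxide oxygen trans to the oxirane oxygen, silyloxy trans to the oxirane) | C1[C@H](O[Si](C)(C)C(C)(C)C)[C@H]2O[C@H]2[C@@]([O-])(COCc2ccccc2)C1=O.[K+] | intermediate (not isolated)
12 | potassium alkoxide corresponding to 13 with O⁻ in place of the 5-silyloxy group | C1[C@H](O[Si](C)(C)C(C)(C)C)[C@@H]([O-])[C@@H]2O[C@]2(COCc2ccccc2)C1=O.[K+] | intermediate (not isolated)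
13 | (1S,4S,5S,6S)-1-[(benzyloxy)methyl]-4,5-bis[(tert-butyldimethylsilyl)oxy]-7-oxabicyclo[4.1.0]heptan-2-one | C1[C@H](O[Si](C)(C)C(C)(C)C)[C@@H](O[Si](C)(C)C(C)(C)C)[C@@H]2O[C@]2(COCc2ccccc2)C1=O | intermediate
14 | sodium enolate of 13 (C2–C3 enolate) | C1([O-])=C[C@H](O[Si](C)(C)C(C)(C)C)[C@@H](O[Si](C)(C)C(C)(C)C)[C@@H]2O[C@]12COCc1ccccc1.[Na+] | intermediate (not isolated)
15 | (1S,3S,4S,5S,6S)-1-[(benzyloxy)methyl]-4,5-bis[(tert-butyldimethylsilyl)oxy]-3-hydroxy-7-oxabicyclo[4.1.0]heptan-2-one | O[C@H]1[C@H](O[Si](C)(C)C(C)(C)C)[C@@H](O[Si](C)(C)C(C)(C)C)[C@@H]2O[C@]2(COCc2ccccc2)C1=O | intermediate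
16 | acetic anhydride | CC(=O)OC(C)=O | starting material
17 | (1R,2R,3R,4S,5S,6S)-1-[(benzyloxy)methyl]-4,5-bis[(tert-butyldimethylsilyl)oxy]-7-oxabicyclo[4.1.0]heptane-2,3-diol | O[C@H]1[C@H](O[Si](C)(C)C(C)(C)C)[C@@H](O[Si](C)(C)C(C)(C)C)[C@@H]2O[C@]2(COCc2ccccc2)[C@@H]1O | intermediate (not isolated)
18 | (1S,2R,3R,4S,5S,6S)-1-[(benzyloxy)methyl]-4,5-bis[(tert-butyldimethylsilyl)oxy]-7-oxabicyclo[4.1.0]heptane-2,3-diyl diacetate | CC(=O)O[C@H]1[C@H](O[Si](C)(C)C(C)(C)C)[C@@H](O[Si](C)(C)C(C)(C)C)[C@@H]2O[C@]2(COCc2ccccc2)[C@@H]1OC(C)=O | intermediate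
19 | [(1S,2R,3R,4S,5S,6S)-2,3-diacetoxy-4,5-bis[(tert-butyldimethylsilyl)oxy]-7-oxabicyclo[4.1.0]heptan-1-yl]methyl benzoate | CC(=O)O[C@H]1[C@H](O[Si](C)(C)C(C)(C)C)[C@@H](O[Si](C)(C)C(C)(C)C)[C@@H]2O[C@]2(COC(=O)c2ccccc2)[C@@H]1OC(C)=O | intermediate
20 | [(1S,2R,3S,4R,5R,6S)-2,3-diacetoxy-4,5-dihydroxy-7-oxabicyclo[4.1.0]heptan-1-yl]methyl benzoate | CC(=O)O[C@H]1[C@H](O)[C@@H](O)[C@@H]2O[C@]2(COC(=O)c2ccccc2)[C@@H]1OC(C)=O | target

**Step count and risks**
Total step count: 9. Longest linear sequence: 9 steps (1 → 20).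

The three steps most likely to fail:

Step 5 (the proposed new cascade). The C3 methylene may migrate in place of the oxirane carbon, or the ketone enolate may expel the 4-silyloxy group before capture. A wrong C2 epimer of 9 would also need a chelating counter-ion in place of potassium. The fallback uses known chemistry only, sets out from enone 2 and comes back at alkoxide 11. It reverses the order of ring expansion and epoxidation, so that an alkenyl carbon, the classical migrating group, moves. Enone 2 and 4 (THF, −78 °C, 1,2-addition anti to the silyloxy group) give the bromomagnesium alkoxide F1, capped with TMSCl as the enyne TMS ether F2. The conditions of step 4 with 7 give the TMS-protected benzyloxymethyl ketone F3 and, after citric acid in MeOH, the cyclopentenyl ketol F4. Al(Ot-Bu)3 in toluene at 60 °C brings about the chelate-controlled (syn rotamer) acyloin ring expansion to the cyclohexenone ketol F5, whose tertiary hydroxyl sits on the face of the silyloxy group. TMSCl/imidazole gives the silyl ether F6, mCPBA (CH2Cl2, NaHCO3, 0 °C) attacks the face opposite both silyloxy groups to give the epoxide F7, and citric acid in MeOH frees the epoxy ketol F8. KN(SiMe3)2/18-crown-6 turns F8 into 11, which goes on to 12 and 13 by the ordinary Payne shift and TBSOTf capture of step 5.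

Step 4 (gold oxidation with O–H insertion). The oxirane oxygen or the silyl ether may intercept the gold carbene, and simple addition of benzyl alcohol to the alkyne may compete. The fallback sets out from 3 and comes back at 9. CH2=CHMgBr (THF, −78 °C, same facial sense as step 3) gives the vinyl carbinol F9. OsO4 (cat.)/NMO in acetone/water gives the triol F10 (both side-chain epimers serve). Bu2SnO, then benzyl bromide and CsF in DMF, benzylates the primary hydroxyl through the stannylene acetal to give the benzyl ether diol F11. Dess–Martin periodinane then oxidises the secondary alcohol to 9.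

Step 8 (benzyl ether to benzoate). RuO4 may degrade the arene or give partial debenzylation instead of clean benzylic oxidation. The fallback sets out from 18 and comes back at 19. Hydrogenolysis (H2, Pd(OH)2 on carbon, EtOAc) gives the primary alcohol F12, which is benzoylated with benzoyl chloride, pyridine and DMAP at 0 °C.

**Further compounds**
F1 | step 5 | bromomagnesium alkoxide of 1-ethynyl-4-[(tert-butyldimethylsilyl)oxy]cyclopent-2-en-1-ol (ethynyl trans to the silyloxy group) | C1[C@H](O[Si](C)(C)C(C)(C)C)C=C[C@]1(C#C)O[Mg]Br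
F2 | step 5 | enyne TMS ether, 1-ethynyl-1-[(trimethylsilyl)oxy]-4-[(tert-butyldimethylsilyl)oxy]cyclopent-2-ene | C1[C@H](O[Si](C)(C)C(C)(C)C)C=C[C@]1(C#C)O[Si](C)(C)C
F3 | step 5 | TMS-protected benzyloxymethyl ketone of the cyclopentene series | C1[C@H](O[Si](C)(C)C(C)(C)C)C=C[C@]1(C(=O)COCc1ccccc1)O[Si](C)(C)C
F4 | step 5 | cyclopentenyl ketol, 2-(benzyloxy)-1-{1-hydroxy-4-[(tert-butyldimethylsilyl)oxy]cyclopent-2-en-1-yl}ethan-1-one | C1[C@H](O[Si](C)(C)C(C)(C)C)C=C[C@]1(C(=O)COCc1ccccc1)O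
F5 | step 5 | cyclohexenone ketol, 2-[(benzyloxy)methyl]-2-hydroxy-5-[(tert-butyldimethylsilyl)oxy]cyclohex-3-en-1-one (hydroxyl cis to the silyloxy group) | C1[C@H](O[Si](C)(C)C(C)(C)C)C=C[C@@](O)(COCc2ccccc2)C1=O
F6 | step 5 | silyl ether (TMS) of F5 | C1[C@H](O[Si](C)(C)C(C)(C)C)C=C[C@@](O[Si](C)(C)C)(COCc2ccccc2)C1=O
F7 | step 5 | epoxide of F6 (oxirane trans to both silyloxy groups) | C1[C@H](O[Si](C)(C)C(C)(C)C)[C@H]2O[C@H]2[C@@](O[Si](C)(C)C)(COCc2ccccc2)C1=O
F8 | step 5 | epoxy ketol, the free alcohol of alkoxide 11 | C1[C@H](O[Si](C)(C)C(C)(C)C)[C@H]2O[C@H]2[C@@](O)(COCc2ccccc2)C1=O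
F9 | step 4 | vinyl carbinol, 2-ethenyl-4-[(tert-butyldimethylsilyl)oxy]-6-oxabicyclo[3.1.0]hexan-2-ol (hydroxyl cis to the oxirane oxygen) | C1[C@H](O[Si](C)(C)C(C)(C)C)[C@H]2O[C@H]2[C@@]1(C=C)O
F10 | step 4 | triol, 1-{4-[(tert-butyldimethylsilyl)oxy]-2-hydroxy-6-oxabicyclo[3.1.0]hexan-2-yl}ethane-1,2-diol (side-chain carbinol as epimer mixture) | C1[C@H](O[Si](C)(C)C(C)(C)C)[C@H]2O[C@H]2[C@@]1(C(O)CO)O
F11 | step 4 | benzyl ether diol, 2-(benzyloxy)-1-{4-[(tert-butyldimethylsilyl)oxy]-2-hydroxy-6-oxabicyclo[3.1.0]hexan-2-yl}ethan-1-ol (side-chain carbinol as epimer mixture) | C1[C@H](O[Si](C)(C)C(C)(C)C)[C@H]2O[C@H]2[C@@]1(C(O)COCc1ccccc1)O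
F12 | step 8 | primary alcohol, (1S,2R,3R,4S,5S,6S)-1-(hydroxymethyl)-4,5-bis[(tert-butyldimethylsilyl)oxy]-7-oxabicyclo[4.1.0]heptane-2,3-diyl diacetate | CC(=O)O[C@H]1[C@H](O[Si](C)(C)C(C)(C)C)[C@@H](O[Si](C)(C)C(C)(C)C)[C@@H]2O[C@]2(CO)[C@@H]1OC(C)=O
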